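**Retrosynthetic overview** (locants are those of the octahydronaphthalene core: C1 carries N, C4 the oxane, C6 the ring methyl)

1. The formamide comes from an isocyanate and that from a C1 carboxylic acid (Curtius). The chloro-oxane comes from 6-endo chloroetherification of a tertiary alcohol, made by Felkin–Anh addition of a homoprenyl Grignard reagent to a C4 acetyl group.
2. Ring B comes from an intramolecular Diels–Alder reaction. The methacrylate ester of a temporary tertiary alcohol at C6 adds to the semicyclic diene C3=C4–C4a=C8a, forming C2–C3 and C1–C8a and a lactone bridge over ring A.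
3. Enabling feature: in ring A the methyl-bearing alkene carbon C6 lies 1,4 across the ring from C8a, the neighbour of the N-bearing quaternary C1. The one carbon on C1 (the later formyl carbon) can therefore be tied to C6 as an O–C(=O) bridge (a 2-oxabicyclo[3.2.2]nonan-3-one). Afterwards the ester oxygen leaves C6 to give the C5=C6 alkene and the carbonyl becomes N–CHO.
4. Ring order: ring A by ring-closing enyne metathesis (which also makes the diene); ring B plus the temporary lactone bridge in the key step; bridge opened; oxane ring last.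
5. Absolute configuration enters once (C6, asymmetric Corey–Chaykovsky epoxidation) and is relayed: C6 → C1 and C8a (tether) → C4a (bridge) → C4 (equilibration) → oxane C2 (Felkin–Anh) → oxane C5 (chair cyclisation).

Key step: step 6

Remark: the sense of induction of the epoxidation catalyst in step 2 is assumed by analogy with other alkyl methyl ketones; if it proves opposite, the antipodal binaphthol is used.

Step 1
Reactants: 1 but-3-yn-2-one; 2 1,2-bis(trimethylsilyloxy)ethane
Product: 3 2-ethynyl-2-methyl-1,3-dioxolane
Conditions: TMSOTf (2 mol %), CH2Cl2, −78 °C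
Reagents that add atoms: none
Why: Silyl-triflate-catalysed ketalisation with the bis-silyl ether of glycol works at low temperature on the ynone without conjugate addition to the triple bond; no stereocentre is formed.

Step 2
Reactants: 4 hex-5-en-2-one
Product: 5 (R)-2-(but-3-en-1-yl)-2-methyloxirane
Conditions: Me3S(O)I, NaH, THF; then 4, LaLi3[(R)-binaphthoxide]3 (5 mol %), (2,4,6-(MeO)3C6H2)3P=O (5 mol %), 5 Å MS, THF, rt
Reagents that add atoms: trimethylsulfoxonium iodide, C[S+](C)(C)=O.[I-]
Why: Catalytic asymmetric Corey–Chaykovsky epoxidation, in which the heterobimetallic binaphthoxide binds ketone and ylide and delivers the methylene to one face of the methyl ketone, sets the quaternary centre (the later C6) as R.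

Step 3
Reactants: 3 2-ethynyl-2-methyl-1,3-dioxolane; 5 (R)-2-(but-3-en-1-yl)-2-methyloxirane
Product: 6 (R)-4-methyl-1-(2-methyl-1,3-dioxolan-2-yl)oct-7-en-1-yn-4-ol
Conditions: n-BuLi, THF, −78 °C; BF3·OEt2; then 5, −78 °C
Reagents that add atoms: none
Why: BF3-promoted epoxide alkynylation by the lithium acetylide occurs at the unhindered CH2 terminus, so the tertiary carbinol centre is untouched and the ketal survives at −78 °C.

Step 4
Reactants: 6 (R)-4-methyl-1-(2-methyl-1,3-dioxolan-2-yl)oct-7-en-1-yn-4-ol
Product: 7 (R)-1-methyl-3-[1-(2-methyl-1,3-dioxolan-2-yl)ethenyl]cyclohex-3-en-1-ol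
Conditions: second-generation Grubbs catalyst RuCl2(H2IMes)(PCy3)(=CHPh) (5 mol %), ethylene (1 atm), PhMe, 60 °C
Reagents that add atoms: none
Why: Ring-closing enyne metathesis in the exo mode turns the 1,7-enyne into a 1-vinylcyclohexene, which builds ring A and the C3=C4–C4a=C8a diene at once; the remote stereocentre is unchanged.

Step 5
Reactants: 7 (R)-1-methyl-3-[1-(2-methyl-1,3-dioxolan-2-yl)ethenyl]cyclohex-3-en-1-ol; 8 methacryloyl chloride
Product: 9 (R)-1-methyl-3-[1-(2-methyl-1,3-dioxolan-2-yl)ethenyl]cyclohex-3-en-1-yl 2-methylprop-2-enoate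
Conditions: n-BuLi, THF, −78 °C; then 8, −78 → 0 °C
Reagents that add atoms: none
Why: O-Acylation of the lithium tertiary alkoxide by the acid chloride (ester formation) installs the dienophile; the low temperature avoids conjugate addition and leaves the ketal alone.

Step 6
Reactants: 9 (R)-1-methyl-3-[1-(2-methyl-1,3-dioxolan-2-yl)ethenyl]cyclohex-3-en-1-yl 2-methylprop-2-enoate
Product: 10 (1R,6R,8aS)-6-hydroxy-1,6-dimethyl-4-(2-methyl-1,3-dioxolan-2-yl)-1,2,3,5,6,7,8,8a-octahydronaphthalene-1-carboxylic acid 1,6-lactone (C4=C4a alkene; the O–C(=O) bridge spans ring A from C6 to the carboxyl carbon on C1)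
Conditions: PhMe (0.01 M), BHT (10 mol %), base-washed sealed tube, 165 °C
Reagents that add atoms: none
Why: Thermal, concerted but asynchronous normal-demand [4+2] cycloaddition between the tethered methacrylate C2=C1 and the semicyclic diene C3=C4–C4a=C8a; the closest known reaction type is the ester-tethered type 1 intramolecular Diels–Alder reaction of dienyl acrylates to fused or bridged lactones. Ring B closes as the cyclohexene of the cycloaddition, and the seven-membered lactone closes as the three-atom bridge of a 2-oxabicyclo[3.2.2]nonan-3-one over ring A, which adopts a boat. C8a is controlled by C6, because the pseudoaxial C6–O bond can deliver the dienophile only to its own face of the diene; C1 is controlled by the tether, which reaches C6 only when the carbonyl lies endo over C4a and C5, so the carboxyl carbon ends cis to the C8a–C8 bond and the methyl exo. The step needs regioselectivity (C1 to C8a, C2 to C3), which the two-atom O–C(=O) link enforces because it cannot span to C3 and which the ortho/para preference of the 2,3,4-substituted diene supports. It also needs the s-cis diene, favoured by the quaternary ketal carbon on C4, and suppression of ester elimination and methacrylate polymerisation, handled by base-washed glass, high dilution and BHT.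

Step 7
Reactants: 10 the bridged lactone from step 6
Product: 11 (1R,4S,4aR,6R,8aS)-6-hydroxy-1,6-dimethyl-4-(2-methyl-1,3-dioxolan-2-yl)decahydronaphthalene-1-carboxylic acid 1,6-lactone (cis ring fusion)
Conditions: Mn(dpm)3 (10 mol %; dpm = dipivaloylmethanate), PhSiH3, t-BuOOH, i-PrOH, rt
Reagents that add atoms: none
Why: Hydrogen-atom-transfer hydrogenation (manganese hydride, stepwise radical) reduces the hindered tetrasubstituted alkene; in the bridged lactone the hydrogen at C4a can only end on the face away from the bridge (the other epimer would need a trans junction that ring B cannot span), which sets the cis ring fusion, while C4 should form with its substituent equatorial on the locked ring B (4S) and is corrected in step 8.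

Step 8
Reactants: 11 the saturated bridged lactone from step 7
Product: 12 (1R,4R,4aR,8aS)-4-acetyl-1,6-dimethyl-1,2,3,4,4a,7,8,8a-octahydronaphthalene-1-carboxylic acid
Conditions: TsOH·H2O, wet PhMe, 90 °C
Reagents that add atoms: water, O
Why: Acid hydrolyses the ketal and then cleaves the tertiary lactone by alkyl–oxygen ionisation and E1 proton loss (as in tert-butyl ester cleavage), where loss of H-5 is expected because the departing carboxylate sits over the C4a–C5 edge and the C5=C6 isomer should be the less strained cis-octalin; the freed methyl ketone epimerises through its enol to 4R, in which acetyl is equatorial in the now flexible cis-decalin (in the 4S epimer it would be syn-axial to C8).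

Step 9
Reactants: 12 (1R,4R,4aR,8aS)-4-acetyl-1,6-dimethyl-1,2,3,4,4a,7,8,8a-octahydronaphthalene-1-carboxylic acid; 13 5-bromo-2-methylpent-2-ene
Product: 15 (1R,4R,4aR,8aS)-4-[(2R)-2-hydroxy-6-methylhept-5-en-2-yl]-1,6-dimethyl-1,2,3,4,4a,7,8,8a-octahydronaphthalene-1-carboxylic acid, via (4-methylpent-3-en-1-yl)magnesium bromide 14 (not isolated)
Conditions: 13, Mg, THF; then 12, LaCl3·2LiCl, THF, −20 → 0 °C; aq. NH4Cl
Reagents that add atoms: none
Why: Felkin–Anh addition of the homoprenyl Grignard reagent to the methyl ketone (the Lewis acid suppresses enolisation), with C4a as the large group anti to the incoming nucleophile and C4–H flanking its path, should give the 2R tertiary alcohol; the carboxylate is inert.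

Step 10
Reactants: 15 the hydroxy acid from step 9
Product: 16 (1R,4R,4aR,8aS)-4-[(2R,5S)-5-chloro-2,6,6-trimethyloxan-2-yl]-1,6-dimethyl-1,2,3,4,4a,7,8,8a-octahydronaphthalene-1-carboxylic acid
Conditions: NCS, Ph3P=S (10 mol %), CH2Cl2, −20 → 0 °C
Reagents that add atoms: N-chlorosuccinimide, O=C1CCC(=O)N1Cl
Why: Chloronium-induced 6-endo (Markovnikov) etherification, in which the tertiary hydroxyl opens the chloriranium ion at the dimethyl-substituted carbon through a chair with the decalin group equatorial, methyl axial and chlorine equatorial, should give the 2R,5S oxane (Cl trans to the decalin); assistance by the internal nucleophile should make the side-chain alkene react before the ring alkene.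

Step 11
Reactants: 16 the chloro-oxane acid from step 10
Product: 18 the tertiary isocyanate (compound 16 with N=C=O in place of CO2H on C1 and the same configuration), via acyl azide 17 (not isolated)
Conditions: (PhO)2P(O)N3, Et3N, PhMe, rt → 90 °C
Reagents that add atoms: diphenylphosphoryl azide, O=P(N=[N+]=[N-])(Oc1ccccc1)Oc1ccccc1
Why: In the Curtius rearrangement the acyl azide loses N2 with 1,2-shift of C1 to nitrogen with retention, so the C1–N bond forms with the configuration of the acid and the former lactone carbonyl becomes the isocyanate carbon.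

Step 12
Reactants: 18 the tertiary isocyanate from step 11
Product: 19 N-[(1R,4R,4aR,8aS)-4-[(2R,5S)-5-chloro-2,6,6-trimethyloxan-2-yl]-1,6-dimethyl-1,2,3,4,4a,7,8,8a-octahydronaphthalen-1-yl]formamide (CNP0241933.7)
Conditions: LiEt3BH, THF, −78 °C; aq. NH4Cl
Reagents that add atoms: none
Why: Hydride addition to the isocyanate carbon (isocyanate-to-formamide reduction) gives the N-formyl group; at −78 °C the hindered secondary chloride and the alkene should stay untouched and no stereocentre changes.

**Compound list**

1 | but-3-yn-2-one | CC(=O)C#C | starting material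
2 | 1,2-bis(trimethylsilyloxy)ethane | C[Si](C)(C)OCCO[Si](C)(C)C | starting material
3 | 2-ethynyl-2-methyl-1,3-dioxolane | C#CC1(C)OCCO1 | intermediate
4 | hex-5-en-2-one | CC(=O)CCC=C | starting material
5 | (R)-2-(but-3-en-1-yl)-2-methyloxirane | C[C@@]1(CCC=C)CO1 | intermediate
6 | (R)-4-methyl-1-(2-methyl-1,3-dioxolan-2-yl)oct-7-en-1-yn-4-ol | C[C@@](O)(CCC=C)CC#CC1(C)OCCO1 | intermediate
7 | (R)-1-methyl-3-[1-(2-methyl-1,3-dioxolan-2-yl)ethenyl]cyclohex-3-en-1-ol | C[C@]1(O)CC(C(=C)C2(C)OCCO2)=CCC1 | intermediate
8 | methacryloyl chloride | CC(=C)C(=O)Cl | starting material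
9 | (R)-1-methyl-3-[1-(2-methyl-1,3-dioxolan-2-yl)ethenyl]cyclohex-3-en-1-yl 2-methylprop-2-enoate | C[C@]1(OC(=O)C(C)=C)CC(C(=C)C2(C)OCCO2)=CCC1 | intermediate
10 | (1R,6R,8aS)-6-hydroxy-1,6-dimethyl-4-(2-methyl-1,3-dioxolan-2-yl)-1,2,3,5,6,7,8,8a-octahydronaphthalene-1-carboxylic acid 1,6-lactone | C[C@]14CC2=C(C3(C)OCCO3)CC[C@@](C)(C(=O)O4)[C@H]2CC1 | intermediate
11 | (1R,4S,4aR,6R,8aS)-6-hydroxy-1,6-dimethyl-4-(2-methyl-1,3-dioxolan-2-yl)decahydronaphthalene-1-carboxylic acid 1,6-lactone | C[C@]14C[C@H]2[C@@H](C3(C)OCCO3)CC[C@@](C)(C(=O)O4)[C@H]2CC1 | intermediate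
12 | (1R,4R,4aR,8aS)-4-acetyl-1,6-dimethyl-1,2,3,4,4a,7,8,8a-octahydronaphthalene-1-carboxylic acid | CC1=C[C@H]2[C@H](C(C)=O)CC[C@@](C)(C(=O)O)[C@H]2CC1 | intermediate
13 | 5-bromo-2-methylpent-2-ene | CC(C)=CCCBr | starting material
14 | (4-methylpent-3-en-1-yl)magnesium bromide | CC(C)=CCC[Mg]Br | intermediate (not isolated)
15 | (1R,4R,4aR,8aS)-4-[(2R)-2-hydroxy-6-methylhept-5-en-2-yl]-1,6-dimethyl-1,2,3,4,4a,7,8,8a-octahydronaphthalene-1-carboxylic acid | CC1=C[C@H]2[C@H]([C@@](O)(C)CCC=C(C)C)CC[C@@](C)(C(=O)O)[C@H]2CC1 | intermediate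
16 | (1R,4R,4aR,8aS)-4-[(2R,5S)-5-chloro-2,6,6-trimethyloxan-2-yl]-1,6-dimethyl-1,2,3,4,4a,7,8,8a-octahydronaphthalene-1-carboxylic acid | CC1=C[C@H]2[C@H]([C@@]3(C)CC[C@H](Cl)C(C)(C)O3)CC[C@@](C)(C(=O)O)[C@H]2CC1 | intermediate
17 | acyl azide of 16 (C(=O)N3 on C1) | CC1=C[C@H]2[C@H]([C@@]3(C)CC[C@H](Cl)C(C)(C)O3)CC[C@@](C)(C(=O)N=[N+]=[N-])[C@H]2CC1 | intermediate (not isolated)
18 | tertiary isocyanate (16 with N=C=O in place of CO2H on C1) | CC1=C[C@H]2[C@H]([C@@]3(C)CC[C@H](Cl)C(C)(C)O3)CC[C@@](C)(N=C=O)[C@H]2CC1 | intermediate
19 | N-[(1R,4R,4aR,8aS)-4-[(2R,5S)-5-chloro-2,6,6-trimethyloxan-2-yl]-1,6-dimethyl-1,2,3,4,4a,7,8,8a-octahydronaphthalen-1-yl]formamide | CC1=C[C@H]2[C@H]([C@@]3(C)CC[C@H](Cl)C(C)(C)O3)CC[C@@](C)(NC=O)[C@H]2CC1 | target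

**Step count and risks**

Total step count: 12. Longest linear sequence: 11 steps (4 → 5 → 6 → 7 → 9 → 10 → 11 → 12 → 15 → 16 → 18 → 19; the one-step branch 1 → 3 joins at step 3 and is equally long).

The three steps most likely to fail:

1. Step 6. The cycloaddition may not take place because the ester must adopt the disfavoured s-cis conformation and ring A a boat in the transition state, while thermal elimination of the tertiary ester and polymerisation of the methacrylate compete.
 Fallback, setting out from 7 and returning at 10: the tether is given up and the same bonds are formed intermolecularly under catalyst control. Dienol 7 is silylated (Et3SiOTf, 2,6-lutidine) to the triethylsilyl ether F1. F1 undergoes an enantioselective Diels–Alder reaction with methacrolein under a triflimide-activated proline-derived oxazaborolidinium catalyst (CH2Cl2, −78 °C), whose enantiomer is chosen to attack the diene face syn to the C6 oxygen, to give the endo aldehyde F2. Pinnick oxidation (NaClO2, NaH2PO4, 2-methylbut-2-ene) gives the acid F3, and Bu4NF frees the hydroxy acid F4. Yamaguchi lactonisation (2,4,6-trichlorobenzoyl chloride, Et3N, then DMAP, PhMe, heat) closes the bridge to 10; only the adduct with the carboxyl syn to the C6 oxygen can lactonise, so this step also removes exo or wrong-face material.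

2. Step 8. Proton loss from the C6 cation may be poorly regioselective (H-5 against H-7), and acid equilibration may erode any kinetic preference.
 Fallback, setting out from 11 and returning at 12: the alkene position is fixed by a regiospecific reductive elimination in place of the proton loss. The crude acid mixture from 11 is treated with I2 and NaHCO3 in MeCN–H2O. Iodolactonisation re-closes the C6–O lactone in both regioisomers and gives two constitutionally different, separable iodolactones: the 5-iodo lactone F5 (from 12) and the 7-iodo lactone F6 (from the C6=C7 isomer). Zinc dust in AcOH then converts F5 by reductive anti-elimination of iodide and carboxylate into pure 12; F6 can be returned to the acid equilibration.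

3. Step 10. The chloronium ion may form on the ring alkene as well (poor site selectivity), and 5-exo closure may compete with the 6-endo mode.

Further compounds
F1 | step 6 | triethylsilyl ether of 7, (R)-triethyl({1-methyl-3-[1-(2-methyl-1,3-dioxolan-2-yl)ethenyl]cyclohex-3-en-1-yl}oxy)silane | C[C@]1(O[Si](CC)(CC)CC)CC(C(=C)C2(C)OCCO2)=CCC1
F2 | step 6 | (1R,6R,8aS)-1,6-dimethyl-4-(2-methyl-1,3-dioxolan-2-yl)-6-(triethylsilyloxy)-1,2,3,5,6,7,8,8a-octahydronaphthalene-1-carbaldehyde | C[C@]1(O[Si](CC)(CC)CC)CC2=C(C3(C)OCCO3)CC[C@@](C)(C=O)[C@H]2CC1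
F3 | step 6 | (1R,6R,8aS)-1,6-dimethyl-4-(2-methyl-1,3-dioxolan-2-yl)-6-(triethylsilyloxy)-1,2,3,5,6,7,8,8a-octahydronaphthalene-1-carboxylic acid | C[C@]1(O[Si](CC)(CC)CC)CC2=C(C3(C)OCCO3)CC[C@@](C)(C(=O)O)[C@H]2CC1
F4 | step 6 | (1R,6R,8aS)-6-hydroxy-1,6-dimethyl-4-(2-methyl-1,3-dioxolan-2-yl)-1,2,3,5,6,7,8,8a-octahydronaphthalene-1-carboxylic acid | C[C@]1(O)CC2=C(C3(C)OCCO3)CC[C@@](C)(C(=O)O)[C@H]2CC1
F5 | step 8 | 4-acetyl-6-hydroxy-5-iodo-1,6-dimethyldecahydronaphthalene-1-carboxylic acid 1,6-lactone (iodine on C5 anti to the lactone oxygen; other centres as in 12) | C[C@]14[C@H](I)[C@H]2[C@H](C(C)=O)CC[C@@](C)(C(=O)O4)[C@H]2CC1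
F6 | step 8 | 4-acetyl-6-hydroxy-7-iodo-1,6-dimethyldecahydronaphthalene-1-carboxylic acid 1,6-lactone (iodine on C7 anti to the lactone oxygen; other centres as in 12) | C[C@]14C[C@H]2[C@H](C(C)=O)CC[C@@](C)(C(=O)O4)[C@H]2C[C@@H]1I
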